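**Plan**
- Cuts: (a) C3–C4 of ring C, back to an ortho-formyl aryl 1-arylvinyl ether; (b) the C2=C3 methylene, back to the carbonyl of an aryl ester joining O1 of ring A to the ring B acid; (c) the aryl C8–CH2 bond; (d) the Cα–CH2(prenyl) bond inside the lavandulyl unit.
- Forward: the lavandulyl iodide is made by auxiliary alkylation; ring A (from 5-methoxyresorcinol) is iodinated, cross-coupled with the side chain, formylated and freed at O1; it is esterified with the ring B acid, the ester carbonyl is methylenated, ring C is closed, and three MOM groups are removed.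
- Enabling feature: C4 hangs on C4a of ring A, ortho to C8a–O1, so an aldehyde C4–H and an O1-bound C2=C3 enol ether sit in a 1,6-relationship. C2 stays trigonal and non-epimerisable until ring C closes.
- Stereochemistry: the side-chain centre comes from (S)-4-benzyl-2-oxazolidinone (Evans alkylation); C2 (S) comes from the chiral rhodium catalyst in the ring closure.

Key step: step 14

Remark: "lavandulyl" means 5-methyl-2-(prop-1-en-2-yl)hex-4-en-1-yl. Its stereocentre is (S) by CIP rules while its CH2 carries O, I or Zn (or is the imide carbonyl) and becomes (R) once that CH2 carries the arene; the spatial arrangement never changes.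
Remark: the sense of induction in step 14 cannot be predicted with certainty. The DTBM-SEGPHOS enantiomer that presents the Re face of C2 is chosen by trial, with no change to the route.

Step 1
Reactants: 1 (S)-4-benzyl-2-oxazolidinone; 2 3-methylbut-2-enoyl chloride
Product: 4 (S)-4-benzyl-3-(3-methylbut-2-enoyl)oxazolidin-2-one, via lithium oxazolidinide 3 (not isolated)
Conditions: n-BuLi, THF, −78 °C; then 2, −78 to 0 °C
Reagents that add atoms: none
Why: N-acylation of a lithiated oxazolidinone by an acid chloride is the standard entry to Evans imides and, unlike amine-base methods, does not deconjugate the senecioyl unit through a vinylketene.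

Step 2
Reactants: 4; 5 prenyl bromide (1-bromo-3-methylbut-2-ene)
Product: 7 (S)-4-benzyl-3-[(2S)-5-methyl-2-(prop-1-en-2-yl)hex-4-enoyl]oxazolidin-2-one, via sodium dienolate 6 (not isolated)
Conditions: NaN(SiMe3)2, THF, −78 °C; then 5, −78 to −30 °C
Reagents that add atoms: none
Why: Deconjugative Evans alkylation: γ-deprotonation gives the sodium-chelated (Z)-dienolate, which the allylic bromide attacks at Cα on the face opposite the benzyl group, setting the (2S) centre while the alkene moves out of conjugation to become the isopropenyl group.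

Step 3
Reactants: 7
Product: 8 (S)-lavandulol [(2S)-5-methyl-2-(prop-1-en-2-yl)hex-4-en-1-ol]
Conditions: LiBH4, MeOH (1.1 equiv), Et2O, 0 °C
Reagents that add atoms: none
Why: Borohydride reductive cleavage of the N-acyl oxazolidinone (standard auxiliary removal) gives the primary alcohol without enolising the α-centre and returns the auxiliary.

Step 4
Reactants: 8
Product: 9 (S)-lavandulyl iodide [(3S)-3-(iodomethyl)-2,6-dimethylhepta-1,5-diene]
Conditions: I2, PPh3, imidazole, CH2Cl2, 0 °C to rt
Reagents that add atoms: iodine (II)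
Why: Appel-type iodination proceeds by SN2 displacement of the alkoxyphosphonium ion at the primary carbon, so the neighbouring stereocentre and both alkenes are untouched.

Step 5
Reactants: 10 5-methoxyresorcinol
Product: 11 1-methoxy-3,5-bis(methoxymethoxy)benzene
Conditions: MOMCl, i-Pr2NEt, CH2Cl2, 0 °C to rt
Reagents that add atoms: chloromethyl methyl ether (COCCl)
Why: Williamson-type O-alkylation of both phenols with MOMCl installs the directing and protecting groups needed for the two ortho-metalations.

Step 6
Reactants: 11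
Product: 13 2-iodo-5-methoxy-1,3-bis(methoxymethoxy)benzene, via aryllithium 12 (not isolated)
Conditions: n-BuLi, THF, 0 °C; then I2, −78 °C to rt
Reagents that add atoms: iodine (II)
Why: Directed ortho-metalation occurs at C2, the position flanked by both MOM ethers, and iodinolysis of the aryllithium gives the aryl iodide.

Step 7
Reactants: 9; 13
Product: 15 5-methoxy-1,3-bis(methoxymethoxy)-2-[(2R)-lavandulyl]benzene, via alkylzinc iodide 14 (not isolated)
Conditions: Zn dust (activated with BrCH2CH2Br and Me3SiCl), LiCl, THF, 40 °C; then 13, Pd(OAc)2 (2 mol %), SPhos (4 mol %), THF, 50 °C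
Reagents that add atoms: none
Why: Negishi sp3–sp2 cross-coupling of a primary alkylzinc iodide (LiCl-promoted zinc insertion) with a di-ortho-substituted aryl iodide is well served by the Pd/SPhos catalyst, and the stereocentre, β to zinc, takes no part.

Step 8
Reactants: 15
Product: 17 6-methoxy-2,4-bis(methoxymethoxy)-3-[(2R)-lavandulyl]benzaldehyde, via aryllithium 16 (not isolated)
Conditions: n-BuLi, TMEDA, THF, −20 to 0 °C; then DMF, −78 to 0 °C; H2O
Reagents that add atoms: N,N-dimethylformamide (CN(C)C=O)
Why: Directed ortho-metalation at either of the two equivalent ring positions between OMOM and OMe, then formylation with DMF, places the future C4 carbon ortho to what becomes O1.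

Step 9
Reactants: 17
Product: 18 2-hydroxy-6-methoxy-4-(methoxymethoxy)-3-[(2R)-lavandulyl]benzaldehyde
Conditions: conc. HCl (cat.), MeOH, 0 °C to rt, stopped at mono-deprotection
Reagents that add atoms: none
Why: Acid-catalysed acetal exchange selectively removes the MOM group ortho to the formyl group, whose cleavage is accelerated by hydrogen bonding and chelation to the carbonyl (well established for ortho-acyl aryl MOM ethers), leaving the distal MOM ether and the alkenes intact.

Step 10
Reactants: 19 2,4-dihydroxybenzoic acid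
Product: 21 2,4-bis(methoxymethoxy)benzoic acid, via methoxymethyl ester 20 (not isolated)
Conditions: NaH, MOMCl, DMF, 0 °C to rt; then aq. NaOH, MeOH, 50 °C; AcOH to pH 5 at 0 °C
Reagents that add atoms: chloromethyl methyl ether (COCCl)
Why: Exhaustive Williamson alkylation with MOMCl followed by saponification of the labile MOM ester in the same flask gives the protected acid.

Step 11
Reactants: 18; 21
Product: 22 2-formyl-3-methoxy-5-(methoxymethoxy)-6-[(2R)-lavandulyl]phenyl 2,4-bis(methoxymethoxy)benzoate
Conditions: EDC·HCl, DMAP, CH2Cl2, 0 °C to rt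
Reagents that add atoms: none
Why: Steglich esterification (carbodiimide activation with DMAP acyl transfer) acylates the hindered, hydrogen-bonded phenol under neutral conditions that spare the MOM ethers and the aldehyde.

Step 12
Reactants: 22
Product: 23 2-(dimethoxymethyl)-3-methoxy-5-(methoxymethoxy)-6-[(2R)-lavandulyl]phenyl 2,4-bis(methoxymethoxy)benzoate
Conditions: HC(OMe)3, PPTS (cat.), MeOH, rt
Reagents that add atoms: trimethyl orthoformate (COC(OC)OC); methanol (CO)
Why: Acid-catalysed acetalisation with orthoformate as water scavenger masks the aldehyde, which would otherwise be methylenated in preference to the ester in step 13.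

Step 13
Reactants: 23
Product: 25 2-{[1-(2,4-bis(methoxymethoxy)phenyl)ethenyl]oxy}-6-methoxy-4-(methoxymethoxy)-3-[(2R)-lavandulyl]benzaldehyde, via enol ether acetal 24 (not isolated)
Conditions: Cp2TiMe2 (3 equiv), toluene, 70 °C, dark; filtration through basic Al2O3; then SiO2 wetted with 5% aq. oxalic acid, CH2Cl2, 0 °C; Et3N quench
Reagents that add atoms: dimethyltitanocene (C[Ti](C)(C1C=CC=C1)C1C=CC=C1); water (O)
Why: Petasis methylenation (Cp2Ti=CH2, oxatitanacyclobutane, loss of Cp2Ti=O) converts the aryl ester into the aryl 1-arylvinyl ether under neutral conditions, after which the dimethyl acetal of the trioxygenated benzaldehyde, which should ionise far faster than an aryl vinyl ether is C-protonated, is hydrolysed selectively on weakly acidic wet silica.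

Step 14
Reactants: 25
Product: 26 (2S)-2-[2,4-bis(methoxymethoxy)phenyl]-5-methoxy-7-(methoxymethoxy)-8-[(2R)-lavandulyl]chroman-4-one
Conditions: [Rh(cod)Cl]2 (2.5 mol %), DTBM-SEGPHOS (5.5 mol %, the enantiomer that gives the 2S chromanone), Na[B(3,5-(CF3)2C6H3)4] (5 mol %), 1,4-dioxane, 4 Å MS, 60 °C
Reagents that add atoms: none
Why: Proposed new method: the aldehyde C4–H adds oxidatively to the cationic bisphosphine complex of monovalent rhodium to give an acyl hydride of trivalent rhodium, the O1-bound C2=C3 enol ether coordinates, the hydride inserts at C2 to put rhodium on C3, and C–C reductive elimination from the seven-membered acyl–alkyl rhodacycle forms C3–C4. The closest known reaction type is the rhodium-catalysed endo- and enantioselective intramolecular hydroacylation of 2-(2-substituted allyl)benzaldehydes to 3-substituted tetralones, of which this is the oxygen-tethered aryl vinyl ether analogue. Ring C closes in a 6-endo-trig mode with respect to the alkene. C2 is the only new stereocentre and is set under catalyst control in the hydride insertion, the chiral pocket of the bulky bisphosphine presenting the Re face of C2 to Rh–H (giving 2S), with the remote side-chain centre expected to act as a spectator. The step needs endo over exo closure (exo would give a 2-aryl-2-methylbenzofuran-3-one) and ring closure before decarbonylation or migration of the side-chain alkenes; the fully substituted C2, which resists a tertiary C–Rh bond, and the short O1 tether flanked by the coordinating 5-OMe should secure both. The enol ether has no allylic hydrogen, so the carbonyl-ene path is closed, and the neutral medium avoids both acid-triggered Prins closure to a flavylium ion and base-triggered opening of ring C that would erase C2.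

Step 15
Reactants: 26
Product: 27 kurarinone [(2S)-2-(2,4-dihydroxyphenyl)-7-hydroxy-5-methoxy-8-[(2R)-lavandulyl]chroman-4-one]
Conditions: NaHSO4·SiO2, CH2Cl2, rt
Reagents that add atoms: none
Why: Heterogeneous mild acid hydrolysis of aryl MOM ethers at room temperature releases the three phenols without base (which would open ring C and racemise C2) and without strong acid (which would add the 7-OH to the side-chain alkene).

**Compound list**
1 | (S)-4-benzyl-2-oxazolidinone | O=C1N[C@@H](Cc2ccccc2)CO1 | starting material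
2 | 3-methylbut-2-enoyl chloride | CC(C)=CC(=O)Cl | starting material
3 | lithium (S)-4-benzyl-2-oxooxazolidin-3-ide | [Li+].O=C1[N-][C@@H](Cc2ccccc2)CO1 | intermediate
4 | (S)-4-benzyl-3-(3-methylbut-2-enoyl)oxazolidin-2-one | CC(C)=CC(=O)N1[C@@H](Cc2ccccc2)COC1=O | intermediate
5 | prenyl bromide (1-bromo-3-methylbut-2-ene) | CC(C)=CCBr | starting material
6 | sodium (Z)-dienolate of 4 | [Na+].C=C(C)/C=C(\[O-])N1[C@@H](Cc2ccccc2)COC1=O | intermediate
7 | (S)-4-benzyl-3-[(2S)-5-methyl-2-(prop-1-en-2-yl)hex-4-enoyl]oxazolidin-2-one | C=C(C)[C@H](CC=C(C)C)C(=O)N1[C@@H](Cc2ccccc2)COC1=O | intermediate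
8 | (S)-lavandulol, (2S)-5-methyl-2-(prop-1-en-2-yl)hex-4-en-1-ol | C=C(C)[C@H](CC=C(C)C)CO | intermediate
9 | (S)-lavandulyl iodide, (3S)-3-(iodomethyl)-2,6-dimethylhepta-1,5-diene | C=C(C)[C@H](CC=C(C)C)CI | intermediate
10 | 5-methoxyresorcinol | COc1cc(O)cc(O)c1 | starting material
11 | 1-methoxy-3,5-bis(methoxymethoxy)benzene | COCOc1cc(OC)cc(OCOC)c1 | intermediate
12 | [4-methoxy-2,6-bis(methoxymethoxy)phenyl]lithium | [Li]c1c(OCOC)cc(OC)cc1OCOC | intermediate
13 | 2-iodo-5-methoxy-1,3-bis(methoxymethoxy)benzene | COCOc1cc(OC)cc(OCOC)c1I | intermediate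
14 | [(2S)-5-methyl-2-(prop-1-en-2-yl)hex-4-en-1-yl]zinc iodide | C=C(C)[C@H](CC=C(C)C)C[Zn]I | intermediate
15 | 5-methoxy-1,3-bis(methoxymethoxy)-2-[(2R)-5-methyl-2-(prop-1-en-2-yl)hex-4-en-1-yl]benzene | C=C(C)[C@H](CC=C(C)C)Cc1c(OCOC)cc(OC)cc1OCOC | intermediate
16 | aryllithium of 15, lithiated between OMOM and OMe | C=C(C)[C@H](CC=C(C)C)Cc1c(OCOC)cc(OC)c([Li])c1OCOC | intermediate
17 | 6-methoxy-2,4-bis(methoxymethoxy)-3-[(2R)-lavandulyl]benzaldehyde | C=C(C)[C@H](CC=C(C)C)Cc1c(OCOC)cc(OC)c(C=O)c1OCOC | intermediate
18 | 2-hydroxy-6-methoxy-4-(methoxymethoxy)-3-[(2R)-lavandulyl]benzaldehyde | C=C(C)[C@H](CC=C(C)C)Cc1c(OCOC)cc(OC)c(C=O)c1O | intermediate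
19 | 2,4-dihydroxybenzoic acid | O=C(O)c1ccc(O)cc1O | starting material
20 | methoxymethyl 2,4-bis(methoxymethoxy)benzoate | COCOC(=O)c1ccc(OCOC)cc1OCOC | intermediate
21 | 2,4-bis(methoxymethoxy)benzoic acid | COCOc1ccc(C(=O)O)c(OCOC)c1 | intermediate
22 | 2-formyl-3-methoxy-5-(methoxymethoxy)-6-[(2R)-lavandulyl]phenyl 2,4-bis(methoxymethoxy)benzoate | C=C(C)[C@H](CC=C(C)C)Cc1c(OCOC)cc(OC)c(C=O)c1OC(=O)c1ccc(OCOC)cc1OCOC | intermediate
23 | 2-(dimethoxymethyl)-3-methoxy-5-(methoxymethoxy)-6-[(2R)-lavandulyl]phenyl 2,4-bis(methoxymethoxy)benzoate | C=C(C)[C@H](CC=C(C)C)Cc1c(OCOC)cc(OC)c(C(OC)OC)c1OC(=O)c1ccc(OCOC)cc1OCOC | intermediate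
24 | 1-{1-[2-(dimethoxymethyl)-3-methoxy-5-(methoxymethoxy)-6-[(2R)-lavandulyl]phenoxy]ethenyl}-2,4-bis(methoxymethoxy)benzene | C=C(C)[C@H](CC=C(C)C)Cc1c(OCOC)cc(OC)c(C(OC)OC)c1OC(=C)c1ccc(OCOC)cc1OCOC | intermediate
25 | 2-{[1-(2,4-bis(methoxymethoxy)phenyl)ethenyl]oxy}-6-methoxy-4-(methoxymethoxy)-3-[(2R)-lavandulyl]benzaldehyde | C=C(C)[C@H](CC=C(C)C)Cc1c(OCOC)cc(OC)c(C=O)c1OC(=C)c1ccc(OCOC)cc1OCOC | intermediate
26 | (2S)-2-[2,4-bis(methoxymethoxy)phenyl]-5-methoxy-7-(methoxymethoxy)-8-[(2R)-lavandulyl]chroman-4-one | C=C(C)[C@H](CC=C(C)C)Cc1c(OCOC)cc(OC)c2c1O[C@H](c1ccc(OCOC)cc1OCOC)CC2=O | intermediate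
27 | kurarinone, (2S)-2-(2,4-dihydroxyphenyl)-7-hydroxy-5-methoxy-8-[(2R)-5-methyl-2-(prop-1-en-2-yl)hex-4-en-1-yl]chroman-4-one | C=C(C)[C@H](CC=C(C)C)Cc1c(O)cc(OC)c2c1O[C@H](c1ccc(O)cc1O)CC2=O | target

**Step count and risks**
Total steps: 15. Longest linear sequence: 12 steps (steps 1–4, 7–9, 11–15).

Steps most likely to fail:

1. Step 14 (Proposed new method). What may go wrong: insufficient facial discrimination in the Rh–H insertion, exo insertion, decarbonylation of the acyl rhodium hydride, or rhodium hydride migration of the side-chain alkenes. Fallback with known chemistry, setting out from 18 and returning at 26: addition of HC≡CMgBr (excess, THF, 0 °C) to 18 would give the propargylic alcohol F1. Oxidation with MnO2 (CH2Cl2) would give the ynone F2. Treatment with Et2NH in EtOH would close it, through the enaminone and 6-endo oxa-Michael addition, to the 5-methoxy-7-(methoxymethoxy)-8-lavandulylchromone F3. Separately, commercial 4-bromoresorcinol would be converted with MOMCl and i-Pr2NEt into 1-bromo-2,4-bis(methoxymethoxy)benzene F4, and bromine–lithium exchange (n-BuLi, −78 °C), B(Oi-Pr)3 and aqueous work-up would give 2,4-bis(methoxymethoxy)phenylboronic acid F5. Rhodium-catalysed asymmetric 1,4-addition of F5 to F3 ([Rh(OH)(cod)]2, an electron-poor chiral biaryl bisphosphine, toluene–H2O), a known route to 5,7-dioxygenated flavanones, would give 26 with C2 set in the arylation.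

2. Step 13. What may go wrong: sluggish methylenation of the doubly ortho-flanked ester, or hydrolysis of the enol ether while the acetal is being removed. Fallback, setting out from 18 and returning at 25: the aldehyde would be carried at the alcohol level so that no acid is needed after the enol ether exists. NaBH4 (MeOH, 0 °C) would reduce 18 to the salicyl alcohol F6. Selective silylation of the primary hydroxyl (TBSCl, imidazole, CH2Cl2) would give the silyl ether F7. Steglich esterification with 21 would give the ester F8, and Cp2TiMe2 (toluene, 70 °C) the enol ether F9. Bu4NF buffered with AcOH would give the benzylic alcohol F10, and MnO2 (CH2Cl2, rt) would oxidise it to 25.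

3. Step 15. What may go wrong: acid-promoted ionisation of the C2–O1 bond, with loss of configuration once the ring B phenols are free, or addition of the freed 7-OH to the isopropenyl group. Fallback, setting out from 26 and returning at 27: Me3SiOTf with 2,2'-bipyridyl (CH2Cl2, 0 °C) would convert the three aryl MOM ethers, by acetal exchange through a bipyridinium salt and without free Brønsted acid, into the tris(trimethylsilyl) ether F11. Brief stirring in MeOH–H2O with AcOH (1 equiv) would hydrolyse it to 27.

**Further compounds**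
F1 | step 14 | 1-{2-hydroxy-6-methoxy-4-(methoxymethoxy)-3-[(2R)-lavandulyl]phenyl}prop-2-yn-1-ol (carbinol centre unassigned) | C=C(C)[C@H](CC=C(C)C)Cc1c(OCOC)cc(OC)c(C(O)C#C)c1O
F2 | step 14 | 1-{2-hydroxy-6-methoxy-4-(methoxymethoxy)-3-[(2R)-lavandulyl]phenyl}prop-2-yn-1-one | C=C(C)[C@H](CC=C(C)C)Cc1c(OCOC)cc(OC)c(C(=O)C#C)c1O
F3 | step 14 | 5-methoxy-7-(methoxymethoxy)-8-[(2R)-lavandulyl]-4H-chromen-4-one | C=C(C)[C@H](CC=C(C)C)Cc1c(OCOC)cc(OC)c2c1OC=CC2=O
F4 | step 14 | 1-bromo-2,4-bis(methoxymethoxy)benzene | COCOc1ccc(Br)c(OCOC)c1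
F5 | step 14 | 2,4-bis(methoxymethoxy)phenylboronic acid | COCOc1ccc(B(O)O)c(OCOC)c1
F6 | step 13 | 2-(hydroxymethyl)-3-methoxy-5-(methoxymethoxy)-6-[(2R)-lavandulyl]phenol | C=C(C)[C@H](CC=C(C)C)Cc1c(OCOC)cc(OC)c(CO)c1O
F7 | step 13 | 2-{[(tert-butyldimethylsilyl)oxy]methyl}-3-methoxy-5-(methoxymethoxy)-6-[(2R)-lavandulyl]phenol | C=C(C)[C@H](CC=C(C)C)Cc1c(OCOC)cc(OC)c(CO[Si](C)(C)C(C)(C)C)c1O
F8 | step 13 | 2-{[(tert-butyldimethylsilyl)oxy]methyl}-3-methoxy-5-(methoxymethoxy)-6-[(2R)-lavandulyl]phenyl 2,4-bis(methoxymethoxy)benzoate | C=C(C)[C@H](CC=C(C)C)Cc1c(OCOC)cc(OC)c(CO[Si](C)(C)C(C)(C)C)c1OC(=O)c1ccc(OCOC)cc1OCOC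
F9 | step 13 | tert-butyldimethylsilyl ether of F10 | C=C(C)[C@H](CC=C(C)C)Cc1c(OCOC)cc(OC)c(CO[Si](C)(C)C(C)(C)C)c1OC(=C)c1ccc(OCOC)cc1OCOC
F10 | step 13 | (2-{[1-(2,4-bis(methoxymethoxy)phenyl)ethenyl]oxy}-6-methoxy-4-(methoxymethoxy)-3-[(2R)-lavandulyl]phenyl)methanol | C=C(C)[C@H](CC=C(C)C)Cc1c(OCOC)cc(OC)c(CO)c1OC(=C)c1ccc(OCOC)cc1OCOC
F11 | step 15 | 7,2',4'-tris-O-(trimethylsilyl)kurarinone | C=C(C)[C@H](CC=C(C)C)Cc1c(O[Si](C)(C)C)cc(OC)c2c1O[C@H](c1ccc(O[Si](C)(C)C)cc1O[Si](C)(C)C)CC2=O
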